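A direct plan would decorate the intact phloroglucinol ring A1. Houben–Hoesch acylation would give 2,4,6-trihydroxybenzophenone A2, and twofold Mannich aminomethylation would give its 3,5-bis(dimethylaminomethyl) derivative A3. Both CH2NMe2 arms would then become prenyl groups by o-quinone methide formation and alkenyl transfer from (2-methylprop-1-en-1-yl)boronic acid A4. Its weakest steps would be:
- the twofold deaminative alkenyl transfer, because two successive, very electron-rich o-quinone methides would have to be trapped before they oligomerise, re-add amine or cyclise onto the first prenyl alkene;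
- the double aminomethylation, because it adds one-carbon arms and a step without adding complexity, and risks methylene-bridged dimers;
- the ring acylation, because it needs gaseous HCl for days and a separate hydrolysis for one C–C bond.

The ring of the target alternates oxygen-bearing carbons (C2, C4, C6) with carbon-substituted ones (C1 benzoyl, C3 and C5 prenyl), the pattern of a folded 1,3,5,7-tetracarbonyl chain. The route therefore never uses a preformed phloroglucinol: ring bonds C5–C6 and C6–C1 are disconnected to acyclic triketone 7, which already carries the benzoyl and both prenyl groups on the future C1, C3 and C5, and to dimethyl carbonate as C6. The key step inserts this carbon, closes the ring by Claisen cyclisation and aromatises it in one operation. Ring acylation, aminomethylation and prenyl transfer to an arene do not occur, so C/O-, mono/bis- and gem-selectivity are fixed by connectivity.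

Key step: step 4

Assumption: 6, 7 and 9 are drawn as keto forms although they should exist mainly as enols; the CH(prenyl) centres of 7 and 9 are configurationally labile and disappear on aromatisation, so the route poses no stereochemical problem.

Step 1
Reactants: 1 2-methylbut-3-en-2-ol; 2 triethyl orthoacetate (1,1,1-triethoxyethane)
Product: 4 ethyl 5-methylhex-4-enoate, via mixed ketene acetal 3 (not isolated)
Conditions: 2 (2 equiv), EtCO2H (0.05 equiv), 140 °C, EtOH distilled off
Reagents that add atoms: none
Why: Johnson–Claisen rearrangement, in which acid-catalysed exchange gives ketene acetal 3 and its [3,3]-sigmatropic shift joins the acetate carbon to the terminal vinyl carbon, leaving the trisubstituted prenyl-type alkene; no stereocentre or alkene geometry arises because the new alkene carries two methyl groups.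

Step 2
Reactants: 5 acetophenone; 4 ethyl 5-methylhex-4-enoate
Product: 6 7-methyl-1-phenyloct-6-ene-1,3-dione
Conditions: NaH (2.2 equiv), THF, 65 °C; 5 added over 2 h to 4 (1.5 equiv); cold 1 M aq. HCl
Reagents that add atoms: none
Why: Crossed Claisen condensation, in which acetophenone enolises on one side only, its sodium enolate attacks the ester carbonyl of 4, the product is withdrawn as the stable sodium 1,3-diketonate and slow addition of the ketone to excess ester suppresses self-aldol; no stereocentre is formed.

Step 3
Reactants: 6 7-methyl-1-phenyloct-6-ene-1,3-dione; 4 ethyl 5-methylhex-4-enoate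
Product: 7 9-methyl-4-(3-methylbut-2-en-1-yl)-1-phenyldec-8-ene-1,3,5-trione
Conditions: 6 (2.0 equiv), LiN(iPr)2 (4.1 equiv), THF, −78 → 0 °C; 4 (1.0 equiv), 0 → 23 °C; cold 1 M aq. HCl; excess 6 recovered
Reagents that add atoms: none
Why: Claisen acylation of a 1,3-diketone 2,4-dianion, in which the second deprotonation of 6 can only occur at C4 (the benzoyl side has no α-hydrogen), this localised carbanion is far more nucleophilic than the diketonate and attacks the ester carbonyl of 4, and the second equivalent of dianion takes up the acidic proton of 7; the CH(prenyl) centre formed is enolisable and of no consequence.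

Step 4
Reactants: 7 9-methyl-4-(3-methylbut-2-en-1-yl)-1-phenyldec-8-ene-1,3,5-trione; 8 dimethyl carbonate
Product: 10 clusiaphenone B, via triketo ester 9 (not isolated)
Conditions: LiN(iPr)2 (3.2 equiv), THF, −78 → 0 °C; added to 8 (1.5 equiv), THF, 0 → 23 °C; then MeOH, 50 °C, Ar; cold 1 M aq. HCl
Reagents that add atoms: none
Why: LiN(iPr)2 should remove the two 1,3-dicarbonyl protons of 7 (C2–H, C4–H) and then a C6–H, the only α-hydrogen left, and the trianion should react at this localised, most basic carbon with dimethyl carbonate to give triketo ester 9 (Claisen-type alkoxycarbonylation of a polyketone polyanion, the ester counterpart of polyanion carboxylation with CO2). In the methanolic lithium methoxide that follows, the most acidic site of 9, the C6 methylene between the benzoyl and the C5 carbonyl group, should attack the un-ionised ester carbonyl C1 in a Claisen (Dieckmann-type) cyclisation, a 6-exo-trig closure, and loss of methoxide gives 2-benzoyl-4,6-diprenylcyclohexane-1,3,5-trione, the keto tautomer of 10, which aromatises irreversibly. The closest known reaction type is the biomimetic Claisen cyclisation of 3,5,7-triketo esters to acylphloroglucinols. No stereocentre is created, and the two labile CH(prenyl) centres of 9 become sp2 ring carbons. The step needs C-acylation at the chain terminus and Claisen in preference to aldol or lactone closure: the first is secured by the charge-localised C6 carbanion of the trianion, the second because the aldol donor C2 of 9 is a hindered tertiary carbon whose adduct cannot aromatise without losing the ester, the aldol acceptor C7 is masked in the diketonate, lactonisation to the 2-pyrone is reversible in methoxide, and aromatisation drains the equilibria towards 10.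

Compound list
1 | 2-methylbut-3-en-2-ol | C=CC(C)(C)O | starting material
2 | triethyl orthoacetate (1,1,1-triethoxyethane) | CCOC(C)(OCC)OCC | starting material
3 | 1-ethoxy-1-[(2-methylbut-3-en-2-yl)oxy]ethene (mixed ketene acetal) | C=C(OCC)OC(C)(C)C=C | intermediate
4 | ethyl 5-methylhex-4-enoate | CCOC(=O)CCC=C(C)C | intermediate
5 | acetophenone | CC(=O)c1ccccc1 | starting material
6 | 7-methyl-1-phenyloct-6-ene-1,3-dione | CC(C)=CCCC(=O)CC(=O)c1ccccc1 | intermediate
7 | 9-methyl-4-(3-methylbut-2-en-1-yl)-1-phenyldec-8-ene-1,3,5-trione | CC(C)=CCCC(=O)C(CC=C(C)C)C(=O)CC(=O)c1ccccc1 | intermediate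
8 | dimethyl carbonate | COC(=O)OC | starting material
9 | methyl 2,4-bis(3-methylbut-2-en-1-yl)-3,5,7-trioxo-7-phenylheptanoate (triketo ester) | COC(=O)C(CC=C(C)C)C(=O)C(CC=C(C)C)C(=O)CC(=O)c1ccccc1 | intermediate
10 | clusiaphenone B ([2,4,6-trihydroxy-3,5-bis(3-methylbut-2-en-1-yl)phenyl](phenyl)methanone) | CC(C)=CCc1c(O)c(CC=C(C)C)c(O)c(C(=O)c2ccccc2)c1O | target

Total step count: 4. Longest linear sequence: 4 steps (1 → 4 → 6 → 7 → 10); ester 4 enters a second time in step 3, and 5 and 8 enter directly.

Steps most likely to fail

Step 4. The third deprotonation at the substituted C6 of 7 may be incomplete, a second trianion may attack the newly formed ester, or ring closure may run in the aldol sense or stop at the lactone instead of giving C-acylation. The fallback grows the chain from the ester end and closes it after a terminal aroylation. It would set out from 4: Claisen self-condensation (NaH, THF, 65 °C) would give ethyl 7-methyl-2-(3-methylbut-2-en-1-yl)-3-oxooct-6-enoate F1. Its 2,4-dianion (NaH, then n-BuLi, THF, 0 °C) would be acetylated at C4 with N-methoxy-N-methylacetamide to ethyl 2,4-bis(3-methylbut-2-en-1-yl)-3,5-dioxohexanoate F2. The trianion of F2 (LiN(iPr)2, 3.2 equiv) would be aroylated at its terminal methyl carbon with methyl benzoate, a non-enolisable acceptor, to ethyl 2,4-bis(3-methylbut-2-en-1-yl)-3,5,7-trioxo-7-phenylheptanoate F3, the ethyl analogue of 9. F3 would be cyclised in a separate operation with Mg(OMe)2 in MeOH. The fallback comes back to the route at 10.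

Step 3. Proton transfer from the enolisable ester to the strongly basic dianion (ester enolisation and self-condensation) may outrun acylation. The fallback replaces acylation by aldol addition and oxidation. It would set out from 4 and 6: i-Bu2AlH (1.0 equiv, CH2Cl2, −78 °C) would reduce 4 to 5-methylhex-4-enal F4. The dianion of 6 (LiN(iPr)2, 2.1 equiv) would add to F4, carbonyl addition being faster than proton transfer, to give 5-hydroxy-9-methyl-4-(3-methylbut-2-en-1-yl)-1-phenyldec-8-ene-1,3-dione F5 as a diastereomer mixture whose centres are lost later. Dess–Martin periodinane (NaHCO3, CH2Cl2) would oxidise F5, and the fallback comes back to the route at 7.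

Step 2. Self-aldol condensation of acetophenone and self-Claisen condensation of the ester may compete with the crossed condensation. The fallback brings in the prenyl-bearing carbon by dianion alkylation instead of with the ester. It would set out from 5: Claisen condensation with ethyl acetate (NaH, THF) would give 1-phenylbutane-1,3-dione F6. Its 2,4-dianion (LiN(iPr)2, 2.1 equiv, THF, 0 °C) would be alkylated at the terminal carbon with 1-bromo-3-methylbut-2-ene, and the fallback comes back to the route at 6.

Further compounds
F1 | step 4 | ethyl 7-methyl-2-(3-methylbut-2-en-1-yl)-3-oxooct-6-enoate | CCOC(=O)C(CC=C(C)C)C(=O)CCC=C(C)C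
F2 | step 4 | ethyl 2,4-bis(3-methylbut-2-en-1-yl)-3,5-dioxohexanoate | CCOC(=O)C(CC=C(C)C)C(=O)C(CC=C(C)C)C(C)=O
F3 | step 4 | ethyl 2,4-bis(3-methylbut-2-en-1-yl)-3,5,7-trioxo-7-phenylheptanoate | CCOC(=O)C(CC=C(C)C)C(=O)C(CC=C(C)C)C(=O)CC(=O)c1ccccc1
F4 | step 3 | 5-methylhex-4-enal | CC(C)=CCCC=O
F5 | step 3 | 5-hydroxy-9-methyl-4-(3-methylbut-2-en-1-yl)-1-phenyldec-8-ene-1,3-dione | CC(C)=CCCC(O)C(CC=C(C)C)C(=O)CC(=O)c1ccccc1
F6 | step 2 | 1-phenylbutane-1,3-dione | CC(=O)CC(=O)c1ccccc1
A1 | direct plan | phloroglucinol (benzene-1,3,5-triol) | Oc1cc(O)cc(O)c1
A2 | direct plan | phenyl(2,4,6-trihydroxyphenyl)methanone (2,4,6-trihydroxybenzophenone) | O=C(c1ccccc1)c1c(O)cc(O)cc1O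
A3 | direct plan | {3,5-bis[(dimethylamino)methyl]-2,4,6-trihydroxyphenyl}(phenyl)methanone | CN(C)Cc1c(O)c(CN(C)C)c(O)c(C(=O)c2ccccc2)c1O
A4 | direct plan | (2-methylprop-1-en-1-yl)boronic acid | CC(C)=CB(O)O
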